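A small charge of reagent already shows how the flask divides it. Reagent meets starting material and gives open intermediate, or meets partner and gives second intermediate. In the earlier runs, open intermediate ends in homo product or target, each counted by the starting material in it, so homo product plus target reads the share of reagent that entered through starting material.

| flask | starting material | partner | reagent | remark | time |
|---|---|---|---|---|---|
| beta | 0.020 M | 1.5 equiv | 1 equiv | run made earlier |  |
| epsilon | 0.020 M | 1.5 equiv | 0.50 equiv | run made earlier |  |
| theta | 0.020 M | 1.5 equiv | 0.75 equiv | run made earlier |  |
| Friday's | 0.020 M (fed, over 4.0 d) | 1.50 equiv | 1.00 equiv | all else is in the flask from the start; the feed brings no volume worth counting | 10 d |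
| Sunday's | 0.020 M | 1.50 equiv | 1.00 equiv | everything together at the start | 10 d |
| Saturday's | 0.020 M (in portions, 5, over 4.0 d) | 1.50 equiv | 1.00 equiv | first portion at the start, last at 4.0 d | 10 d |
| Wednesday's | 0.020 M | 1.50 equiv | 1.00 equiv (fed, over 4.0 d) | all else is in the flask from the start; the feed brings no volume worth counting | 10 d |

- beta (time / d: homo product / %, target / %): 0.333: 37.9, 19.8; 0.833: 38.5, 23.7; 1.67: 39.7, 23.1; 2.50: 39.1, 23.7; 4.00: 40.1, 22.6; 5.00: 40.5, 23.4; 6.00: 40.5, 22.3
- epsilon (time / d: homo product / %, target / %): 0.500: 23.0, 9.6; 1.67: 22.9, 11.3; 3.00: 23.3, 10.0; 4.00: 23.3, 10.1; 6.00: 21.2, 10.4; 8.00: 21.3, 9.0; 10.0: 21.7, 11.3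
- theta (time / d: homo product / %, target / %): 0.833: 31.5, 15.5; 1.25: 31.3, 16.8; 1.67: 30.9, 17.8; 3.00: 32.9, 15.6; 4.00: 31.0, 15.7; 6.00: 31.6, 16.3; 10.0: 31.3, 16.0

(standard deviation of a reading: 1 percentage point)

- a species is counted by the starting material in it: one homo product counts as two
- steps that have been proposed: reagent + partner -> second intermediate; 2 open intermediate -> homo product; partner -> decomposed reagent; open intermediate + second intermediate -> target; second intermediate -> side product; starting material + reagent -> open intermediate

* the flask that comes out highest in amount of homo product, in percent of the starting material charged, or "all alike" when all lie within 1.5 percentage points (Friday's / Sunday's / Saturday's / Wednesday's / all alike)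
* homo product at the end, in percent of the starting material charged, Friday's
* homo product at the end, in percent of the starting material charged, Sunday's
* homo product at the end, in percent of the starting material charged, Saturday's
* homo product at the end, in percent of the starting material charged, Wednesday's

At the last reading the epsilon run, with 0.50 equiv of reagent, holds 66.0 % of its reagent in those two products, and the beta run, with 1 equiv, holds 62.8 %. Counting partner as spent on reagent, the logarithm of the starting material left over that of the partner left gives, as a reading from the beta run, 3.47 for S, the selectivity factor: the rate constant of reagent with starting material divided by that with partner. While both stand, the share entering at a moment is S·c(starting material) / (S·c(starting material) + c(partner)).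

The reckoning here follows from that. Sunday's repeats beta, so its homo product should lie near 40.5 %. In Wednesday's, reagent is fed into both competitors, so the share should stay near 62.8 %. The beta run had made nearly all of its products by 0.333 d, so that is taken as the working time of the reagent in Friday's. By then Friday's has received a fraction 0.0833 of its starting material, which, at that moment and with partner as charged, gives a share of 16.1 %, less than in beta. That share at one moment is taken here as a rough estimate of homo product plus target together.

The forecast gives homo product of 12 % in Friday's, 40 % in Sunday's, 13 % in Saturday's and 52 % in Wednesday's, with Wednesday's highest, holding for Wednesday's that “starting material and partner compete as in batch”.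

    reagent + partner → second intermediate (k = 0.00237 M⁻¹ s⁻¹)
    2 open intermediate → homo product (k = 0.0275 M⁻¹ s⁻¹)
    partner → decomposed reagent (k = 1.24 × 10⁻⁵ s⁻¹)
    open intermediate + second intermediate → target (k = 0.0208 M⁻¹ s⁻¹)
    second intermediate → side product (k = 5.28 × 10⁻⁶ s⁻¹)
    starting material + reagent → open intermediate (k = 0.00717 M⁻¹ s⁻¹)

The flasks end with homo product at 0.544 % in Friday's, 39.5 % in Sunday's, 4.54 % in Saturday's and 82.0 % in Wednesday's, so Wednesday's stands highest, 30 percentage points above the forecast. Wednesday's homo product plus target reach 89.7 %, more than the 62.8 % of beta, and Wednesday's holds 0.0280 M of decomposed reagent, more than the 0.0225 M of Sunday's. Friday's has used 17.8 % of its starting material, where the estimate stood at 16.1 %. For the neighbour of Friday's at 0.0050 M of starting material, with the equivalents held, the working time is taken as longer by the factor 4.00, and S = 3.47 then estimates a share of 43.5 %; that flask used 46.1 % of its starting material.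

All runs were generated by integration with constants of no real substance; scatter was added.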